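## Retrosynthetic overview

1. The target comes from the acetonide-protected glyceryl ester 18 by acetal hydrolysis and selective primary O-acetylation. The glycerol stereocentre is bought in (S)-solketal.
2. The 8,9-seco 1,6-diketone of 18 is unveiled by 1,3-dipolar cycloaddition of ozone (cycloaddition, cycloreversion, cycloaddition, reduction) to the tetrasubstituted C8=C9 alkene of the cis-fused octalin 16. Ring B is a sacrificial ring.
3. 16 is assembled by B-alkyl Suzuki coupling of enol triflate 10 with the side-chain borane 15. The C13 stereocentre is bought in (R)-β-butyrolactone.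
4. The cis-bicycle is built on (R)-carvone, which is ring B: C5 is bought, C10 is set by α'-alkylation then α'-methylation anti to the isopropenyl group, and ring A is closed onto the isopropenyl carbon (gem-dimethyl C4) by a vinylsilane-terminated cation–olefin cyclisation.
5. Ring order: ring B is bought, ring A is formed in step 3, ring B is opened in step 9.

Assumption: (E)-(3-bromoprop-1-en-1-yl)trimethylsilane, (R)-β-butyrolactone and (S)-solketal are taken as catalogue compounds.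

## Route

Step 1
Reactants: 1 (R)-(−)-carvone; 2 (E)-(3-bromoprop-1-en-1-yl)trimethylsilane
Product: 4 (5R,6S)-2-methyl-5-(prop-1-en-2-yl)-6-[(2E)-3-(trimethylsilyl)prop-2-en-1-yl]cyclohex-2-en-1-one, via lithium dienolate 3 (not isolated)
Conditions: LiN(iPr)2, THF, −78 °C; then 2, −78 to 0 °C
Reagents that add atoms: none
Why: Kinetic α'-deprotonation of the enone gives the cross-conjugated enolate, which is C-alkylated by the allylic bromide (enolate alkylation); the new C6 centre (trans to isopropenyl) is erased again in step 2.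

Step 2
Reactants: 4 (5R,6S)-2-methyl-5-(prop-1-en-2-yl)-6-[(2E)-3-(trimethylsilyl)prop-2-en-1-yl]cyclohex-2-en-1-one
Product: 6 (5S,6R)-2,6-dimethyl-5-(prop-1-en-2-yl)-6-[(2E)-3-(trimethylsilyl)prop-2-en-1-yl]cyclohex-2-en-1-one, via lithium enolate 5 (not isolated)
Conditions: LiN(iPr)2, THF/DMPU, −78 °C; then MeI, −78 to −20 °C
Reagents that add atoms: iodomethane (CI)
Why: Second α'-enolate alkylation; MeI attacks the face anti to the adjacent pseudo-axial isopropenyl group (1,2-induction from the bought C5 centre), so the methyl is trans and the silylallyl chain cis to isopropenyl, which sets the quaternary centre (C10 of the target).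

Step 3
Reactants: 6 (5S,6R)-2,6-dimethyl-5-(prop-1-en-2-yl)-6-[(2E)-3-(trimethylsilyl)prop-2-en-1-yl]cyclohex-2-en-1-one
Product: 7 (4aS,8aR)-2,5,5,8a-tetramethyl-4a,5,8,8a-tetrahydronaphthalen-1(4H)-one (cis-fused)
Conditions: CF3CO2H (5 equiv), CH2Cl2, 0 °C to rt; aq NaHCO3
Reagents that add atoms: none
Why: Proton-initiated, vinylsilane-terminated cation–olefin cyclisation: the tertiary cation from the isopropenyl group is captured at the silyl-bearing carbon (β-silyl stabilisation, loss of Me3Si), closing ring A and creating the gem-dimethyl carbon; the cis ring fusion follows from the cis arrangement fixed in step 2.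

Step 4
Reactants: 7 (4aS,8aR)-2,5,5,8a-tetramethyl-4a,5,8,8a-tetrahydronaphthalen-1(4H)-one
Product: 8 (4aS,8aR)-2,5,5,8a-tetramethyl-4a,5,6,7,8,8a-hexahydronaphthalen-1(4H)-one
Conditions: H2 (1 atm), RhCl(PPh3)3 (5 mol%), benzene/EtOH, rt
Reagents that add atoms: none
Why: Homogeneous hydrogenation with Wilkinson's catalyst reduces the cis-disubstituted ring-A alkene and leaves the conjugated trisubstituted enone alone; no stereocentre is formed.

Step 5
Reactants: 8 (4aS,8aR)-2,5,5,8a-tetramethyl-4a,5,6,7,8,8a-hexahydronaphthalen-1(4H)-one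
Product: 10 (4aS,8aR)-2,5,5,8a-tetramethyl-3,4,4a,5,6,7,8,8a-octahydronaphthalen-1-yl trifluoromethanesulfonate, via lithium enolate 9 (not isolated)
Conditions: LiBH(sBu)3, THF, −78 °C; then PhNTf2, −78 to 0 °C
Reagents that add atoms: N-phenylbis(trifluoromethanesulfonimide) (O=S(=O)(N(c1ccccc1)S(=O)(=O)C(F)(F)F)C(F)(F)F)
Why: Conjugate hydride reduction of the β-unsubstituted enone gives the regiodefined enolate (the other α-carbon is quaternary), which is O-triflated; this places the tetrasubstituted C=C exactly where ring B will be cut.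

Step 6
Reactants: 11 (R)-β-butyrolactone
Product: 12 (3S)-3-methylpent-4-enoic acid
Conditions: CH2=CHMgBr (1.3 equiv), CuI (10 mol%), THF/Me2S, −30 °C; then 1 M HCl
Reagents that add atoms: vinylmagnesium bromide (C=C[Mg]Br)
Why: Copper-catalysed SN2 opening of the β-lactone at the alkyl–oxygen carbon with clean inversion turns the bought (R) centre into the (S) acid, which becomes (R)-C13 of the target.

Step 7
Reactants: 12 (3S)-3-methylpent-4-enoic acid; 13 (S)-solketal
Product: 14 [(4R)-2,2-dimethyl-1,3-dioxolan-4-yl]methyl (3S)-3-methylpent-4-enoate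
Conditions: DCC, DMAP (cat.), CH2Cl2, 0 °C to rt
Reagents that add atoms: none
Why: Steglich esterification of the free primary hydroxyl of solketal; neither stereocentre is touched (the descriptor of the dioxolane carbon changes only by priority).

Step 8
Reactants: 14 [(4R)-2,2-dimethyl-1,3-dioxolan-4-yl]methyl (3S)-3-methylpent-4-enoate; 10 (4aS,8aR)-2,5,5,8a-tetramethyl-3,4,4a,5,6,7,8,8a-octahydronaphthalen-1-yl trifluoromethanesulfonate
Product: 16 [(4R)-2,2-dimethyl-1,3-dioxolan-4-yl]methyl (3R)-3-methyl-5-[(4aS,8aR)-2,5,5,8a-tetramethyl-3,4,4a,5,6,7,8,8a-octahydronaphthalen-1-yl]pentanoate, via alkylborane 15 (not isolated)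
Conditions: 9-BBN-H, THF, 0 °C to rt; then 10, PdCl2(dppf) (5 mol%), AsPh3, aq K3PO4, DMF, 50 °C
Reagents that add atoms: none
Why: Anti-Markovnikov hydroboration of the terminal alkene followed by B-alkyl Suzuki–Miyaura coupling with the enol triflate (the same substitution pattern as the well-behaved 2,6,6-trimethylcyclohexenyl triflate) forms the C9–C11 bond; no stereocentre is involved.

Step 9
Reactants: 16 [(4R)-2,2-dimethyl-1,3-dioxolan-4-yl]methyl (3R)-3-methyl-5-[(4aS,8aR)-2,5,5,8a-tetramethyl-3,4,4a,5,6,7,8,8a-octahydronaphthalen-1-yl]pentanoate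
Product: 18 [(4R)-2,2-dimethyl-1,3-dioxolan-4-yl]methyl (3R)-3-methyl-6-oxo-6-[(1R,2S)-1,3,3-trimethyl-2-(3-oxobutyl)cyclohexyl]hexanoate, via ozonide 17 (not isolated)
Conditions: O3, CH2Cl2, −78 °C; then Me2S, −78 °C to rt
Reagents that add atoms: ozone ([O-][O+]=O)
Why: Ozonolysis: 1,3-dipolar cycloaddition of ozone to the only alkene, cycloreversion and re-cycloaddition to the ozonide, then reduction, cleaves ring B to the methyl ketone and the neopentyl ketone; the two ring stereocentres are not enolisable and stay as set.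

Step 10
Reactants: 18 [(4R)-2,2-dimethyl-1,3-dioxolan-4-yl]methyl (3R)-3-methyl-6-oxo-6-[(1R,2S)-1,3,3-trimethyl-2-(3-oxobutyl)cyclohexyl]hexanoate
Product: 19 (2R)-2,3-dihydroxypropyl (3R)-3-methyl-6-oxo-6-[(1R,2S)-1,3,3-trimethyl-2-(3-oxobutyl)cyclohexyl]hexanoate
Conditions: AcOH/H2O (4:1), 40 °C
Reagents that add atoms: none
Why: Acid-catalysed acetal hydrolysis; mildly acidic conditions suppress acyl migration, so the glycerol centre keeps its configuration.

Step 11
Reactants: 19 (2R)-2,3-dihydroxypropyl (3R)-3-methyl-6-oxo-6-[(1R,2S)-1,3,3-trimethyl-2-(3-oxobutyl)cyclohexyl]hexanoate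
Product: 20 (2R)-3-(acetyloxy)-2-hydroxypropyl (3R)-3-methyl-6-oxo-6-[(1R,2S)-1,3,3-trimethyl-2-(3-oxobutyl)cyclohexyl]hexanoate
Conditions: AcCl (1.05 equiv), 2,4,6-collidine, CH2Cl2, −78 °C
Reagents that add atoms: acetyl chloride (CC(Cl)=O)
Why: Kinetically selective acylation of the primary over the secondary hydroxyl at low temperature with a hindered base gives the target.

## Compound list

1 | (R)-(−)-carvone | CC1=CC[C@H](CC1=O)C(C)=C | starting material
2 | (E)-(3-bromoprop-1-en-1-yl)trimethylsilane | C[Si](C)(C)/C=C/CBr | starting material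
3 | kinetic lithium α'-dienolate of carvone | CC1=CC[C@H](C=C1[O-])C(C)=C.[Li+] | intermediate
4 | (5R,6S)-2-methyl-5-(prop-1-en-2-yl)-6-[(2E)-3-(trimethylsilyl)prop-2-en-1-yl]cyclohex-2-en-1-one | CC1=CC[C@@H](C(C)=C)[C@H](C/C=C/[Si](C)(C)C)C1=O | intermediate
5 | lithium α'-enolate of 4 | CC1=CC[C@@H](C(C)=C)C(C/C=C/[Si](C)(C)C)=C1[O-].[Li+] | intermediate
6 | (5S,6R)-2,6-dimethyl-5-(prop-1-en-2-yl)-6-[(2E)-3-(trimethylsilyl)prop-2-en-1-yl]cyclohex-2-en-1-one | CC1=CC[C@@H](C(C)=C)[C@@](C)(C/C=C/[Si](C)(C)C)C1=O | intermediate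
7 | (4aS,8aR)-2,5,5,8a-tetramethyl-4a,5,8,8a-tetrahydronaphthalen-1(4H)-one | CC2=CC[C@H]1C(C)(C)C=CC[C@@]1(C)C2=O | intermediate
8 | (4aS,8aR)-2,5,5,8a-tetramethyl-4a,5,6,7,8,8a-hexahydronaphthalen-1(4H)-one | CC2=CC[C@H]1C(C)(C)CCC[C@@]1(C)C2=O | intermediate
9 | lithium (4aS,8aR)-2,5,5,8a-tetramethyl-3,4,4a,5,6,7,8,8a-octahydronaphthalen-1-olate | CC2CC[C@H]1C(C)(C)CCC[C@@]1(C)C=2[O-].[Li+] | intermediate
10 | (4aS,8aR)-2,5,5,8a-tetramethyl-3,4,4a,5,6,7,8,8a-octahydronaphthalen-1-yl trifluoromethanesulfonate | CC2CC[C@H]1C(C)(C)CCC[C@@]1(C)C=2OS(=O)(=O)C(F)(F)F | intermediate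
11 | (R)-β-butyrolactone, (4R)-4-methyloxetan-2-one | C[C@@H]1CC(=O)O1 | starting material
12 | (3S)-3-methylpent-4-enoic acid | C=C[C@@H](C)CC(=O)O | intermediate
13 | (S)-solketal, [(4S)-2,2-dimethyl-1,3-dioxolan-4-yl]methanol | OC[C@H]1COC(C)(C)O1 | starting material
14 | [(4R)-2,2-dimethyl-1,3-dioxolan-4-yl]methyl (3S)-3-methylpent-4-enoate | C=C[C@@H](C)CC(=O)OC[C@H]1COC(C)(C)O1 | intermediate
15 | [(4R)-2,2-dimethyl-1,3-dioxolan-4-yl]methyl (3R)-5-(9-borabicyclo[3.3.1]nonan-9-yl)-3-methylpentanoate | C1CCC2CCCC1B2CC[C@@H](C)CC(=O)OC[C@H]1COC(C)(C)O1 | intermediate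
16 | [(4R)-2,2-dimethyl-1,3-dioxolan-4-yl]methyl (3R)-3-methyl-5-[(4aS,8aR)-2,5,5,8a-tetramethyl-3,4,4a,5,6,7,8,8a-octahydronaphthalen-1-yl]pentanoate | CC2CC[C@H]1C(C)(C)CCC[C@@]1(C)C=2CC[C@@H](C)CC(=O)OC[C@H]3COC(C)(C)O3 | intermediate
17 | secondary ozonide (1,2,4-trioxolane) across the C1–C2 bond of the octalin of 16; the two ozonide carbons are left undefined | CC12CC[C@H]3C(C)(C)CCC[C@@]3(C)C(CC[C@@H](C)CC(=O)OC[C@H]4COC(C)(C)O4)(OO1)O2 | intermediate
18 | [(4R)-2,2-dimethyl-1,3-dioxolan-4-yl]methyl (3R)-3-methyl-6-oxo-6-[(1R,2S)-1,3,3-trimethyl-2-(3-oxobutyl)cyclohexyl]hexanoate | CC(=O)CC[C@H]1C(C)(C)CCC[C@@]1(C)C(=O)CC[C@@H](C)CC(=O)OC[C@H]2COC(C)(C)O2 | intermediate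
19 | (2R)-2,3-dihydroxypropyl (3R)-3-methyl-6-oxo-6-[(1R,2S)-1,3,3-trimethyl-2-(3-oxobutyl)cyclohexyl]hexanoate | CC(=O)CC[C@H]1C(C)(C)CCC[C@@]1(C)C(=O)CC[C@@H](C)CC(=O)OC[C@H](O)CO | intermediate
20 | (2R)-3-(acetyloxy)-2-hydroxypropyl (3R)-3-methyl-6-oxo-6-[(1R,2S)-1,3,3-trimethyl-2-(3-oxobutyl)cyclohexyl]hexanoate | CC(=O)CC[C@H]1C(C)(C)CCC[C@@]1(C)C(=O)CC[C@@H](C)CC(=O)OC[C@H](O)COC(C)=O | target

## Step count and risks

Total steps: 11. Longest linear sequence: 9 (steps 1–5 and 8–11).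

**Step 3 (cation–olefin ring closure).** Protodesilylation or cation side reactions (hydride shift, carbonyl participation) may outrun cyclisation. The fallback sets out from 1 and returns at 10. LiN(iPr)2 and 4-bromobut-1-ene give (5R,6S)-6-(but-3-en-1-yl)-2-methyl-5-(prop-1-en-2-yl)cyclohex-2-en-1-one F1. LiN(iPr)2/MeI gives (5S,6R)-6-(but-3-en-1-yl)-2,6-dimethyl-5-(prop-1-en-2-yl)cyclohex-2-en-1-one F2, with methyl again anti to isopropenyl. Ring-closing metathesis with the second-generation Grubbs catalyst joins butenyl and isopropenyl to (4aS,8aR)-2,5,8a-trimethyl-4a,7,8,8a-tetrahydronaphthalen-1(4H)-one F3. Simmons–Smith cyclopropanation (Et2Zn, CH2I2) of the ring-A alkene gives the cyclopropane-fused enone F4. Hydrogenolysis (H2, PtO2, AcOH) opens the least hindered cyclopropane bond to the gem-dimethyl group and saturates the enone, giving (4aS,8aR)-2,5,5,8a-tetramethyloctahydronaphthalen-1(2H)-one F5. KN(SiMe3)2/PhNTf2 then gives 10.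

**Step 8 (B-alkyl Suzuki on a hindered enol triflate).** This also removes the risk of epoxide formation in step 9 on the hindered alkene. The fallback sets out from 8 and returns at 18. The enolate 9 is trapped with Me3SiCl as trimethyl{[(4aS,8aR)-2,5,5,8a-tetramethyl-3,4,4a,5,6,7,8,8a-octahydronaphthalen-1-yl]oxy}silane F6. Ozonolysis (O3; Me2S; aqueous work-up) cuts ring B first and gives (1R,2S)-1,3,3-trimethyl-2-(3-oxobutyl)cyclohexane-1-carboxylic acid F7. PhSH/DCC/DMAP gives S-phenyl (1R,2S)-1,3,3-trimethyl-2-(3-oxobutyl)cyclohexane-1-carbothioate F8. F8 is joined to borane 15 in a copper-mediated, palladium-catalysed thioester–alkylborane ketone synthesis (Pd2(dba)3, tri(2-furyl)phosphine, Cu(O2CC4H3S), Cs2CO3, THF), giving 18.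

**Step 11 (primary-selective acetylation; diacetate or acyl migration).** The fallback sets out from 18 and returns at 20. LiOH (THF/H2O, 0 °C) cleaves the glyceryl ester to (3R)-3-methyl-6-oxo-6-[(1R,2S)-1,3,3-trimethyl-2-(3-oxobutyl)cyclohexyl]hexanoic acid F9. The acid, with catalytic Cs2CO3 in DMF at 60 °C, opens (S)-glycidyl acetate F10 (made from (R)-glycidol and Ac2O/pyridine) at the terminal epoxide carbon. This gives 20 with the secondary hydroxyl formed in place.

## Further compounds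

F1 | step 3 | (5R,6S)-6-(but-3-en-1-yl)-2-methyl-5-(prop-1-en-2-yl)cyclohex-2-en-1-one | CC1=CC[C@@H](C(C)=C)[C@H](CCC=C)C1=O
F2 | step 3 | (5S,6R)-6-(but-3-en-1-yl)-2,6-dimethyl-5-(prop-1-en-2-yl)cyclohex-2-en-1-one | CC1=CC[C@@H](C(C)=C)[C@@](C)(CCC=C)C1=O
F3 | step 3 | (4aS,8aR)-2,5,8a-trimethyl-4a,7,8,8a-tetrahydronaphthalen-1(4H)-one | CC2=CC[C@H]1C(C)=CCC[C@@]1(C)C2=O
F4 | step 3 | Simmons–Smith adduct of F3 across the ring-A alkene (cyclopropane carbons undefined) | CC2=CC[C@H]1C3(C)CC3CC[C@@]1(C)C2=O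
F5 | step 3 | (4aS,8aR)-2,5,5,8a-tetramethyloctahydronaphthalen-1(2H)-one (C2 epimers) | CC2CC[C@H]1C(C)(C)CCC[C@@]1(C)C2=O
F6 | step 8 | trimethyl{[(4aS,8aR)-2,5,5,8a-tetramethyl-3,4,4a,5,6,7,8,8a-octahydronaphthalen-1-yl]oxy}silane | CC2CC[C@H]1C(C)(C)CCC[C@@]1(C)C=2O[Si](C)(C)C
F7 | step 8 | (1R,2S)-1,3,3-trimethyl-2-(3-oxobutyl)cyclohexane-1-carboxylic acid | CC(=O)CC[C@H]1C(C)(C)CCC[C@@]1(C)C(=O)O
F8 | step 8 | S-phenyl (1R,2S)-1,3,3-trimethyl-2-(3-oxobutyl)cyclohexane-1-carbothioate | CC(=O)CC[C@H]1C(C)(C)CCC[C@@]1(C)C(=O)Sc1ccccc1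
F9 | step 11 | (3R)-3-methyl-6-oxo-6-[(1R,2S)-1,3,3-trimethyl-2-(3-oxobutyl)cyclohexyl]hexanoic acid | CC(=O)CC[C@H]1C(C)(C)CCC[C@@]1(C)C(=O)CC[C@@H](C)CC(=O)O
F10 | step 11 | (S)-glycidyl acetate, [(2S)-oxiran-2-yl]methyl acetate | CC(=O)OC[C@@H]1CO1
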